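**Remark (one line):** atoms are numbered C1 (carboxyl carbon) to C17 (benzylic carbon), with the ring O1–O2–C3–C4–C5 (O2 on C3); both antipodes of sparteine are taken to be purchasable, and the methoxy silylperoxy ketals are used as mixtures at the ketal carbon, which becomes planar on ionisation.

## Structural features

The target is a 3,3,5,5-tetrasubstituted 1,2-dioxolane (ring O1–O2–C3–C4–C5). C3 carries a methyl group and the acetic acid arm (C2, C1); C5 carries a methyl group and the chain C6–C17, which ends in a phenyl ring on C17. There are four stereocentres and no two are directly adjacent. The quaternary peroxy carbons C3 (R) and C5 (S) are 1,3-related across C4, with the ring methyls trans (arm and chain on opposite faces). The methines C7 (S) and C9 (R) are 1,3-related across C8 in an anti arrangement, and C5 and C7 are 1,3-related across C6. The O–O bond is the fragile element: it does not survive organolithiums, hydrides, low-valent metals, phosphines or hydrogenation, so it has to be introduced after all organometallic chemistry. C3 and C5 bear no hydrogen, so base-induced Kornblum–DeLaMare fragmentation cannot occur, but an enolisable carbonyl at C1 turns the C3–O2 bond into a potential β-leaving group. The difficulty is twofold: the anti-1,3-dimethyl pair sits on a chain with no functional handle for substrate control, and the two quaternary peroxy centres have no strong element controlling them relative to each other or to C7. The key step exploits the strict alternation of CH2 and CH(CH3) from C6 to C10: C9, C8, C7 and C6 can each be inserted into a C–B bond, starting from the C10 boronate of the 8-phenyloctyl stem and leaving boron on C6 as the handle for attaching C5.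

## Logic of the disconnections

**22 ⇒ 20 (by way of 21).** No skeletal bond is cut; the oxidation level of C1 is lowered from acid to alcohol. A carboxyl or ester carbon at C1 would sit β to the cationic C3 needed for ring construction and would acidify the C2 protons, whereas a two-carbon ether arm is inert. The gain is that the acid disappears from every earlier intermediate. The forward step must oxidise a primary alcohol to the acid without touching the O–O bond, the benzylic C17 or any stereocentre.

**20 ⇒ 19.** The O–Si bond of the arm is cut. A bulky silyl ether is needed to carry the arm oxygen through the Lewis acid step. The demand is a fluoride cleavage that spares the peroxide, which the absence of hydrogen on C3 and C5 makes reasonable.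

**19 ⇒ 14 + 18.** C3–C4 and C5–O1 are cut. This takes the dioxolane apart into an alkene holding C4, C5, the C5 methyl and the whole chain, and a four-carbon peroxy ketal holding C3, its methyl, the arm and both oxygens. Both bonds can form in one polar annulation, so the ring, both quaternary carbons and the O–O unit are removed at once and the route becomes convergent. The forward step needs Markovnikov attack through C4 and ring closure faster than proton loss. No element controls C3 or C5, so the step has to be followed by a separation of diastereomers; that is the price of the short endgame.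

**18 ⇒ 17 ⇒ 16 ⇒ 15.** First the peroxide O–Si bond is cut, then the two C3–O bonds of the ketal are traced back to a C=CH2 double bond, then the arm O–Si bond is cut. This reaches a purchasable five-carbon alkenol. The forward ozonolysis must place the carbonyl oxide on the disubstituted carbon and must be worked up without a reductant.

**14 ⇒ 11 + 12 (by way of 13).** C5–C6 is cut. C6 is the carbon on which the iterative homologation leaves boron, and a 1,2-shift from boron onto an alkenyl group forms this sp2–sp3 bond without a transition metal. The alkene end is reduced to a three-carbon bromide. The demand is complete ate-complex formation; the migrating carbon is a CH2, so no stereocentre is at stake.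

**11 ⇒ 3 + 6 (twice) + 7 (twice) (by way of 10, 9 and 8).** C6–C7, C7–C8, C8–C9 and C9–C10 are cut in turn, each as a one-carbon insertion into a C–B bond. The alternating CH2/CH(CH3) pattern maps exactly onto alternating methylene and methyl-carbenoid insertions. Two remote stereocentres and four C–C bonds are reduced to an achiral primary boronate and two small reagents. Each carbenoid cycle must be highly enantioselective under reagent control, with opposite diamine antipodes for C9 and C7. Each insertion must occur once and go to completion, because nothing is purified between cycles.

**3 ⇒ 1 + 2 and 6 ⇒ 4 + 5.** The C10–B bond and the ester C–O bond are cut, reaching purchasable materials. The borylation must substitute a primary bromide without elimination. The esterification must proceed by O-alkylation of the carboxylate, because the carbonyl is flanked by two isopropyl groups.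

## Other disconnections considered

**Alternative 1:** The cut is C3–C4 together with C5–O1, treated as the strategic event. In the forward step SnCl4 removes methoxide from a methoxy silylperoxy ketal, the CH2 terminus of the 2-methylalkene adds to the C3 peroxycarbenium ion, and the silyl-bearing peroxy oxygen captures the tertiary C5 cation to give the silyl ether A1.
- In its favour: one operation builds the ring and both quaternary carbons from two simple partners, the peroxide arrives late, and the peroxide-forming steps are carried by a cheap fragment.
- Against it: C3 is formed by attack on a planar achiral cation and C5 by capture of a planar cation two bonds from C7, so up to four diastereomers can form. A protected arm and a later oxidation are needed. The plan also says nothing about how C7 and C9 are made.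
- Comparison: this is a component of the chosen plan and not a rival. Step 8 is this reaction, its partners are 14 and 18, and A1 is the same compound as 19. In ring construction, mechanism, stereochemical outcome at C3/C5 and step count from the alkene onward the two are equal. Alternative 1 is the better description of where the unresolved stereochemical risk lies, but offers no better answer to it. Where it falls short is the chain: with auxiliary-based alkylations the alkene alone would need roughly twice the operations of steps 1 to 4.

**Alternative 2:** The cut is C5–O1 and O2–C3, with both ring oxygens coming from O2. In the forward step Mn(acac)3 (trivalent manganese) under O2 oxidises the tetrasubstituted cyclopropanol A2 by one electron. Ring opening gives the tertiary C5 radical β to the new C3 ketone, O2 is trapped at C5, and the hydroperoxide closes onto the ketone to give the dioxolan-3-ol A3. A3 lacks C1 and C2, so a later ionisation at C3 and addition of a silyl ketene acetal, then hydrolysis, would be needed.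
- In its favour: no ozone or hydroperoxy ketal is needed, and only the two C5 epimers arise instead of up to four isomers. In the follow-up addition the nucleophile should approach the cyclic peroxycarbenium ion anti to the larger C5 substituent, which places the arm trans to the chain as the target requires. On control of C3 relative to C5 this alternative is the better of the two.
- Against it: C5 is set by O2 capture of a planar radical with no influence from C7. A2 is a regio-defined tetrasubstituted cyclopropanol for which 11 is not a direct precursor; it would take one more carbenoid insertion, conversion to a methyl ketone, a thermodynamic silyl enol ether and a Simmons–Smith reaction, about five further operations. The radical can also divert by β-scission or reduction.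
- Comparison: equal on the unsolved C5/C7 relationship, better on C3/C5 and on peroxide source, clearly worse on step economy and on the accessibility of its precursor.

**Alternative 3:** The cut is C4–C5 and O2–C3. In the forward step SnCl4 ionises the chain silylperoxy ketal A4 to a C5 peroxycarbenium ion, methyl 3-methylbut-3-enoate A5 adds through its CH2 carbon, and the silylperoxy oxygen closes onto the C3 cation to give the methyl ester A6. Saponification then gives the acid.
- In its favour: the full carbon skeleton arrives at the correct oxidation level, with no protecting group and no late oxidation, and A5 is purchasable. The total is eight steps against ten, so on step count this alternative is the better.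
- Against it: the alkene of A5 is deactivated by the ester and can isomerise to the conjugated ester under SnCl4. The C3 cation next to CH2CO2Me can lose a proton instead of closing the ring. Ozonolysis and peroxy ketal handling fall on the valuable chain material, and the sequence after 14 is fully linear, so the longest linear sequence is one step longer. The final saponification exposes a β-peroxy ester to base.
- Comparison: equal in mechanism type and in the lack of control at C3/C5, better in total steps, worse in convergence and in alkene reactivity. The chosen plan keeps it in reserve; A4 and A6 reappear as F4 and F7 in the fallbacks for steps 8 and 10.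

Key step: step 3

## Steps

Step 1
Reactants: 1 (8-bromooctyl)benzene; 2 bis(pinacolato)diboron
Product: 3 4,4,5,5-tetramethyl-2-(8-phenyloctyl)-1,3,2-dioxaborolane
Conditions: CuI (10 mol %), PPh3 (13 mol %), LiOMe (2 equiv), DMF, 25 °C
Reagents that add atoms: none
Why: Copper-catalysed borylation of an alkyl halide: a boryl copper species (monovalent copper) formed from CuI, LiOMe and 2 substitutes the unhindered primary bromide; no stereocentre is involved.

Step 2
Reactants: 4 2,4,6-triisopropylbenzoic acid; 5 ethanol
Product: 6 ethyl 2,4,6-triisopropylbenzoate
Conditions: PPh3, DIAD, THF, 0 °C → rt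
Reagents that add atoms: none
Why: Mitsunobu esterification: the carboxylate is O-alkylated by the ethoxyphosphonium ion, which avoids attack at the carbonyl carbon shielded by two ortho isopropyl groups.

Step 3
Reactants: 3 4,4,5,5-tetramethyl-2-(8-phenyloctyl)-1,3,2-dioxaborolane; 6 ethyl 2,4,6-triisopropylbenzoate; 7 bromochloromethane
Product: 11 2-[(2R,4R)-2,4-dimethyl-12-phenyldodecyl]-4,4,5,5-tetramethyl-1,3,2-dioxaborolane, via (R)-10-phenyldecan-2-yl pinacol boronate 8 (not isolated), via (S)-2-methyl-10-phenyldecyl pinacol boronate 9 (not isolated), via (2S,4R)-4-methyl-12-phenyldodecan-2-yl pinacol boronate 10 (not isolated)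
Conditions: (a) 6, (−)-sparteine, sBuLi, Et2O, −78 °C, then 3, −78 → 35 °C; (b) 7, nBuLi, Et2O, −78 °C → rt; (c) 6, (+)-sparteine, sBuLi, Et2O, −78 °C, then crude 9, −78 → 35 °C; (d) 7, nBuLi, Et2O, −78 °C → rt; aqueous acid wash and short silica plug after each cycle, chromatography of 11 only
Reagents that add atoms: none
Why: Each cycle is a lithiation–borylation homologation, that is, boronate (ate) complex formation followed by a Matteson-type 1,2-metallate rearrangement; the closest known reaction type is the iterative reagent-controlled homologation of pinacol boronic esters with diamine-ligated α-lithio benzoates and ClCH2Li. sBuLi with (−)-sparteine removes the pro-S α-proton of 6 to give a configurationally stable (S)-α-lithio benzoate that attacks boron of 3 with retention; on warming, the 8-phenyloctyl group shifts from boron to carbon anti-periplanar to the departing benzoate, inverts that carbon and forms C9–C10 with C9 set as in the (R)-boronate 8. ClCH2Li, generated from 7 and nBuLi in the presence of 8, forms the chloromethyl ate complex, and the shift of C9 with retention and loss of chloride forms C8–C9 (9). The (R)-carbenoid made with (+)-sparteine repeats the first cycle on 9 and sets C7 while forming C7–C8 (10), and a second ClCH2Li insertion forms C6–C7 and leaves boron on C6 (11). No ring is closed. Each new stereocentre is controlled only by the diamine antipode on lithium and not by the centre already present, so the anti array follows from using the two antipodes in turn, and the migrating carbon keeps its configuration in every shift. The step needs exactly one insertion per cycle and complete migration: ate-complex formation is fast at −78 °C whereas the shift begins only on warming, after excess carbenoid has decomposed, and the bulky triisopropylbenzoate resists attack at its carbonyl and leaves cleanly. The acid wash after each carbenoid cycle removes the diamine, so that none of the first antipode is present when C7 is set.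

Step 4
Reactants: 11 2-[(2R,4R)-2,4-dimethyl-12-phenyldodecyl]-4,4,5,5-tetramethyl-1,3,2-dioxaborolane; 12 2-bromopropene
Product: 14 (4S,6R)-2,4,6-trimethyl-14-phenyltetradec-1-ene, via β-iodoalkyl pinacol boronate 13 (not isolated)
Conditions: 12, tBuLi (2 equiv), THF, −78 °C; then 11, −78 °C; I2, MeOH, −78 °C; NaOMe, MeOH, −78 °C → rt
Reagents that add atoms: none
Why: Zweifel olefination: isopropenyllithium adds to boron, iodine activates the alkenyl group and triggers the 1,2-shift of the C6 methylene from boron to carbon (C5–C6), and methoxide-induced anti elimination of boron and iodide from 13 releases the 1,1-disubstituted alkene. The migrating carbon is a CH2, so C7 and C9 are untouched and no alkene geometry arises.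

Step 5
Reactants: 15 3-methylbut-3-en-1-ol
Product: 16 tert-butyl[(3-methylbut-3-en-1-yl)oxy]diphenylsilane
Conditions: TBDPSCl, imidazole, CH2Cl2, 0 °C → rt
Reagents that add atoms: tert-butyl(chloro)diphenylsilane, CC(C)(C)[Si](Cl)(c1ccccc1)c1ccccc1
Why: Standard silylation of a primary alcohol; the tert-butyldiphenylsilyl ether is chosen because it should survive ozone, SnCl4 at −78 °C and the silylation of the hydroperoxide.

Step 6
Reactants: 16 tert-butyl[(3-methylbut-3-en-1-yl)oxy]diphenylsilane
Product: 17 4-[(tert-butyldiphenylsilyl)oxy]-2-methoxybutan-2-yl hydroperoxide (racemic)
Conditions: O3, CH2Cl2/MeOH, NaHCO3, −78 °C; N2 purge; no reductive work-up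
Reagents that add atoms: ozone, [O-][O+]=O; methanol, CO
Why: Ozonolysis with Criegee fragmentation of the primary ozonide toward the more substituted carbonyl oxide and formaldehyde; methanol traps the carbonyl oxide as the α-methoxy hydroperoxide. The ketal centre is formed without control, which is irrelevant because it is ionised in step 8.

Step 7
Reactants: 17 4-[(tert-butyldiphenylsilyl)oxy]-2-methoxybutan-2-yl hydroperoxide
Product: 18 tert-butyl{3-methoxy-3-[(triethylsilyl)peroxy]butoxy}diphenylsilane (racemic)
Conditions: Et3SiCl, imidazole, DMF, 0 °C
Reagents that add atoms: chlorotriethylsilane, CC[Si](Cl)(CC)CC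
Why: O-Silylation of the hydroperoxide under buffered conditions that leave the acid-labile ketal intact; the triethylsilyl group is the leaving group on the ring-closing oxygen in step 8.

Step 8
Reactants: 14 (4S,6R)-2,4,6-trimethyl-14-phenyltetradec-1-ene; 18 tert-butyl{3-methoxy-3-[(triethylsilyl)peroxy]butoxy}diphenylsilane
Product: 19 tert-butyl{2-[(3S,5S)-5-[(2S,4R)-2,4-dimethyl-12-phenyldodecyl]-3,5-dimethyl-1,2-dioxolan-3-yl]ethoxy}diphenylsilane
Conditions: SnCl4 (1.1 equiv), 18 (1.5 equiv), CH2Cl2, −78 °C; aq. NaHCO3; preparative HPLC
Reagents that add atoms: none
Why: Peroxycarbenium [3+2] annulation: SnCl4 removes methoxide from 18, the CH2 terminus of 14 attacks the peroxycarbenium carbon (C3–C4, Markovnikov), and the silylated peroxy oxygen captures the tertiary C5 cation with loss of the silyl group (C5–O1). C3 and C5 are formed on planar cationic carbons with no nearby controlling element, so a mixture of ring diastereomers is expected, from which the (3S,5S) isomer 19 is to be separated; the trans relationship of the ring methyls can be checked by NOE between the C3 methyl and the C6 protons.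

Step 9
Reactants: 19 tert-butyl{2-[(3S,5S)-5-[(2S,4R)-2,4-dimethyl-12-phenyldodecyl]-3,5-dimethyl-1,2-dioxolan-3-yl]ethoxy}diphenylsilane
Product: 20 2-[(3S,5S)-5-[(2S,4R)-2,4-dimethyl-12-phenyldodecyl]-3,5-dimethyl-1,2-dioxolan-3-yl]ethan-1-ol
Conditions: Bu4NF, AcOH, THF, 0 °C → rt
Reagents that add atoms: none
Why: Fluoride cleavage of the silyl ether; with no hydrogen on C3 or C5 the dioxolane cannot fragment by the Kornblum–DeLaMare pathway, and buffered fluoride should leave the O–O bond intact. The descriptor at C3 stays S because the arm still ranks below C4.

Step 10
Reactants: 20 2-[(3S,5S)-5-[(2S,4R)-2,4-dimethyl-12-phenyldodecyl]-3,5-dimethyl-1,2-dioxolan-3-yl]ethan-1-ol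
Product: 22 2-[(3R,5S)-5-[(2S,4R)-2,4-dimethyl-12-phenyldodecyl]-3,5-dimethyl-1,2-dioxolan-3-yl]acetic acid, via dioxolanyl acetaldehyde 21 (not isolated)
Conditions: TEMPO (20 mol %), PhI(OAc)2 (2.5 equiv), MeCN/H2O 1:1, rt
Reagents that add atoms: water, O
Why: Oxoammonium (TEMPO) oxidation with PhI(OAc)2 as terminal oxidant takes the primary alcohol through aldehyde 21 and its hydrate to the acid under mildly acidic, non-reducing conditions that a dialkyl peroxide and the benzylic CH2 should tolerate. No stereocentre is touched; the C3 descriptor changes from S to R only because the carboxyl arm now outranks C4.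

## Compound list

1 | (8-bromooctyl)benzene | BrCCCCCCCCc1ccccc1 | starting material
2 | bis(pinacolato)diboron | CC1(C)OB(OC1(C)C)B1OC(C)(C)C(C)(C)O1 | starting material
3 | 4,4,5,5-tetramethyl-2-(8-phenyloctyl)-1,3,2-dioxaborolane | CC1(C)OB(CCCCCCCCc2ccccc2)OC1(C)C | intermediate
4 | 2,4,6-triisopropylbenzoic acid | CC(C)c1cc(C(C)C)c(C(=O)O)c(C(C)C)c1 | starting material
5 | ethanol | CCO | starting material
6 | ethyl 2,4,6-triisopropylbenzoate | CCOC(=O)c1c(C(C)C)cc(C(C)C)cc1C(C)C | intermediate
7 | bromochloromethane | ClCBr | starting material
8 | 4,4,5,5-tetramethyl-2-[(2R)-10-phenyldecan-2-yl]-1,3,2-dioxaborolane | C[C@H](CCCCCCCCc1ccccc1)B1OC(C)(C)C(C)(C)O1 | intermediate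
9 | 4,4,5,5-tetramethyl-2-[(2S)-2-methyl-10-phenyldecyl]-1,3,2-dioxaborolane | C[C@H](CCCCCCCCc1ccccc1)CB1OC(C)(C)C(C)(C)O1 | intermediate
10 | 4,4,5,5-tetramethyl-2-[(2S,4R)-4-methyl-12-phenyldodecan-2-yl]-1,3,2-dioxaborolane | C[C@H](CCCCCCCCc1ccccc1)C[C@H](C)B1OC(C)(C)C(C)(C)O1 | intermediate
11 | 2-[(2R,4R)-2,4-dimethyl-12-phenyldodecyl]-4,4,5,5-tetramethyl-1,3,2-dioxaborolane | C[C@H](CCCCCCCCc1ccccc1)C[C@H](C)CB1OC(C)(C)C(C)(C)O1 | intermediate
12 | 2-bromopropene | CC(Br)=C | starting material
13 | 2-[(4S,6R)-1-iodo-2,4,6-trimethyl-14-phenyltetradecan-2-yl]-4,4,5,5-tetramethyl-1,3,2-dioxaborolane (both C2 epimers) | C[C@H](CCCCCCCCc1ccccc1)C[C@H](C)CC(C)(CI)B1OC(C)(C)C(C)(C)O1 | intermediate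
14 | (4S,6R)-2,4,6-trimethyl-14-phenyltetradec-1-ene | C[C@H](CCCCCCCCc1ccccc1)C[C@H](C)CC(C)=C | intermediate
15 | 3-methylbut-3-en-1-ol | CC(=C)CCO | starting material
16 | tert-butyl[(3-methylbut-3-en-1-yl)oxy]diphenylsilane | CC(=C)CCO[Si](c1ccccc1)(c1ccccc1)C(C)(C)C | intermediate
17 | 4-[(tert-butyldiphenylsilyl)oxy]-2-methoxybutan-2-yl hydroperoxide (racemic) | COC(C)(CCO[Si](c1ccccc1)(c1ccccc1)C(C)(C)C)OO | intermediate
18 | tert-butyl{3-methoxy-3-[(triethylsilyl)peroxy]butoxy}diphenylsilane (racemic) | COC(C)(CCO[Si](c1ccccc1)(c1ccccc1)C(C)(C)C)OO[Si](CC)(CC)CC | intermediate
19 | tert-butyl{2-[(3S,5S)-5-[(2S,4R)-2,4-dimethyl-12-phenyldodecyl]-3,5-dimethyl-1,2-dioxolan-3-yl]ethoxy}diphenylsilane | C[C@H](CCCCCCCCc1ccccc1)C[C@H](C)C[C@@]1(C)C[C@](C)(CCO[Si](c2ccccc2)(c2ccccc2)C(C)(C)C)OO1 | intermediate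
20 | 2-[(3S,5S)-5-[(2S,4R)-2,4-dimethyl-12-phenyldodecyl]-3,5-dimethyl-1,2-dioxolan-3-yl]ethan-1-ol | C[C@H](CCCCCCCCc1ccccc1)C[C@H](C)C[C@@]1(C)C[C@](C)(CCO)OO1 | intermediate
21 | 2-[(3R,5S)-5-[(2S,4R)-2,4-dimethyl-12-phenyldodecyl]-3,5-dimethyl-1,2-dioxolan-3-yl]acetaldehyde | C[C@H](CCCCCCCCc1ccccc1)C[C@H](C)C[C@@]1(C)C[C@](C)(CC=O)OO1 | intermediate
22 | 2-[(3R,5S)-5-[(2S,4R)-2,4-dimethyl-12-phenyldodecyl]-3,5-dimethyl-1,2-dioxolan-3-yl]acetic acid | C[C@H](CCCCCCCCc1ccccc1)C[C@H](C)C[C@@]1(C)C[C@](C)(CC(=O)O)OO1 | target

## Step count and least certain steps

Total step count: 10. Longest linear sequence: 6 steps (steps 1, 3, 4, 8, 9, 10; the branches through step 2 and through steps 5 to 7 are equally long). Compounds 13 and 17 to 22 are peroxides or peroxide precursors and should be handled on small scale behind a shield and never concentrated with heating.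

**Step 8.** The most likely failure is poor facial selectivity at both new quaternary centres. C–C bond formation takes place on a planar, achiral peroxycarbenium ion, and ring closure takes place on a planar tertiary cation whose nearest stereocentres (C3 and C7) are only 1,3-related. A near-statistical distribution over up to four C3/C5 diastereomers and a demanding separation must therefore be expected. The assignment of C5 relative to C7 will need correlation with a crystalline derivative of 22. A second failure is proton loss or 1,5-hydride transfer from C9 at the C5 cation competing with ring closure. The fallback reverses the roles of the partners, sets out from 14 and returns at 19. Ozonolysis of 14 in CH2Cl2/MeOH should give (4S,6R)-2-methoxy-4,6-dimethyl-14-phenyltetradecan-2-yl hydroperoxide F3. Et3SiCl and imidazole should convert it into triethyl{[(4S,6R)-2-methoxy-4,6-dimethyl-14-phenyltetradecan-2-yl]peroxy}silane F4. SnCl4 should then ionise F4 to the C5 peroxycarbenium ion, which is annulated with alkene 16 to give 19. The cation to be captured then sits at C3, away from the branched chain and from any hydride donor, and the stereocentres are set in the opposite order. This offers an independent chance of a workable diastereomer distribution but no built-in control, so separation remains necessary.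

**Step 3 (key step).** The most likely failure is incomplete enantioselection in the diamine-mediated deprotonation. Over two carbenoid cycles this becomes contamination by syn diastereomers, which are very hard to remove from an unfunctionalised chain. Incomplete ate-complex formation or migration in any of the four unpurified cycles would also accumulate chains lacking one carbon. The fallback replaces in-flask asymmetric deprotonation by pre-formed, configurationally pure carbenoid precursors; it sets out from 6 and returns at 8 and at 10, and so at 11. Lithiation of 6 with sBuLi and (−)-sparteine and quenching with Me3SnCl should give (S)-1-(trimethylstannyl)ethyl 2,4,6-triisopropylbenzoate F1; the same with (+)-sparteine should give (R)-1-(trimethylstannyl)ethyl 2,4,6-triisopropylbenzoate F2. Each is recrystallised to enantiopurity. Tin–lithium exchange with nBuLi in Et2O at −78 °C regenerates the carbenoid with retention. F1 with 3 then gives 8 and F2 with 9 gives 10, with the ClCH2Li cycles unchanged. The cost is two extra steps and organotin waste.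

**Step 4.** The most likely failure is incomplete boronate formation between the α-substituted alkenyllithium and the β-branched boronate, followed by iodinolysis of the free organolithium and recovery or oxidation of 11. The fallback replaces the boron-to-carbon shift by a copper-catalysed sp3–sp2 coupling; it sets out from 11 and returns at 14. Oxidation of 11 with NaOH and H2O2 should give (2S,4R)-2,4-dimethyl-12-phenyldodecan-1-ol F5. I2, PPh3 and imidazole should give [(9R,11S)-12-iodo-9,11-dimethyldodecyl]benzene F6. Coupling of F6 with isopropenylmagnesium bromide and catalytic Li2CuCl4 in THF should give 14.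

**Step 10.** The most likely failure is ring opening by β-elimination of the peroxy oxygen at the aldehyde stage, because 21 has acidic C2 protons next to the C3–O2 bond, or stalling of the oxidation at the aldehyde. The fallback brings C1 in at the ester oxidation level; it sets out from 14 and returns at 22. F3 and F4 are prepared as described under step 8. SnCl4-promoted annulation of F4 with methyl 3-methylbut-3-enoate should give methyl 2-[(3R,5S)-5-[(2S,4R)-2,4-dimethyl-12-phenyldodecyl]-3,5-dimethyl-1,2-dioxolan-3-yl]acetate F7. Saponification of F7 with LiOH in THF/H2O at 0 °C should give 22. The ester-deactivated alkene and the base step carry their own risk, which is why this is held as a reserve and not used as the main line.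

## Further compounds

F1 | step 3 | (S)-1-(trimethylstannyl)ethyl 2,4,6-triisopropylbenzoate | C[C@@H](OC(=O)c1c(C(C)C)cc(C(C)C)cc1C(C)C)[Sn](C)(C)C
F2 | step 3 | (R)-1-(trimethylstannyl)ethyl 2,4,6-triisopropylbenzoate | C[C@H](OC(=O)c1c(C(C)C)cc(C(C)C)cc1C(C)C)[Sn](C)(C)C
F3 | step 8 | (4S,6R)-2-methoxy-4,6-dimethyl-14-phenyltetradecan-2-yl hydroperoxide (both C2 epimers) | C[C@H](CCCCCCCCc1ccccc1)C[C@H](C)CC(C)(OC)OO
F4 | step 8 | triethyl{[(4S,6R)-2-methoxy-4,6-dimethyl-14-phenyltetradecan-2-yl]peroxy}silane (both C2 epimers) | C[C@H](CCCCCCCCc1ccccc1)C[C@H](C)CC(C)(OC)OO[Si](CC)(CC)CC
F5 | step 4 | (2S,4R)-2,4-dimethyl-12-phenyldodecan-1-ol | C[C@H](CCCCCCCCc1ccccc1)C[C@H](C)CO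
F6 | step 4 | [(9R,11S)-12-iodo-9,11-dimethyldodecyl]benzene | C[C@H](CCCCCCCCc1ccccc1)C[C@H](C)CI
F7 | step 10 | methyl 2-[(3R,5S)-5-[(2S,4R)-2,4-dimethyl-12-phenyldodecyl]-3,5-dimethyl-1,2-dioxolan-3-yl]acetate | C[C@H](CCCCCCCCc1ccccc1)C[C@H](C)C[C@@]1(C)C[C@](C)(CC(=O)OC)OO1
A1 | alternative 1 | tert-butyl{2-[(3S,5S)-5-[(2S,4R)-2,4-dimethyl-12-phenyldodecyl]-3,5-dimethyl-1,2-dioxolan-3-yl]ethoxy}diphenylsilane | C[C@H](CCCCCCCCc1ccccc1)C[C@H](C)C[C@@]1(C)C[C@](C)(CCO[Si](c2ccccc2)(c2ccccc2)C(C)(C)C)OO1
A2 | alternative 2 | 2-[(2S,4R)-2,4-dimethyl-12-phenyldodecyl]-1,2-dimethylcyclopropan-1-ol (ring stereoisomers) | C[C@H](CCCCCCCCc1ccccc1)C[C@H](C)CC1(C)CC1(C)O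
A3 | alternative 2 | (5S)-5-[(2S,4R)-2,4-dimethyl-12-phenyldodecyl]-3,5-dimethyl-1,2-dioxolan-3-ol (both C3 anomers) | C[C@H](CCCCCCCCc1ccccc1)C[C@H](C)C[C@@]1(C)CC(C)(O)OO1
A4 | alternative 3 | triethyl{[(4S,6R)-2-methoxy-4,6-dimethyl-14-phenyltetradecan-2-yl]peroxy}silane (both C2 epimers) | C[C@H](CCCCCCCCc1ccccc1)C[C@H](C)CC(C)(OC)OO[Si](CC)(CC)CC
A5 | alternative 3 | methyl 3-methylbut-3-enoate | COC(=O)CC(C)=C
A6 | alternative 3 | methyl 2-[(3R,5S)-5-[(2S,4R)-2,4-dimethyl-12-phenyldodecyl]-3,5-dimethyl-1,2-dioxolan-3-yl]acetate | C[C@H](CCCCCCCCc1ccccc1)C[C@H](C)C[C@@]1(C)C[C@](C)(CC(=O)OC)OO1
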